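A small charge of G, 0.400 M in the flask called autumn, and a large one, 2.50 M in winter, meet the same racemate of J and L, and you want the excess of E over D along the row.

| flask | J | L | G | remark | time |
|---|---|---|---|---|---|
| Saturday's | 0.50 M | 0.50 M | 0.57 M | run made earlier |  |
| autumn | 0.50 M | 0.50 M | 0.400 M |  | 1.0 h |
| noon | 0.50 M | 0.50 M | 0.600 M |  | 1.0 h |
| dawn | 0.50 M | 0.50 M | 1.00 M |  | 1.0 h |
| midnight | 0.50 M | 0.50 M | 1.50 M |  | 1.0 h |
| winter | 0.50 M | 0.50 M | 2.50 M |  | 1.0 h |

Saturday's run (percent of the J and L together charged)

| time / min | E / % | D / % | J / % |
|---|---|---|---|
| 5.00 | 2.6 | 0 | 48.8 |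
| 15.0 | 8.3 | 0.6 | 43.9 |
| 30.0 | 13.0 | 0 | 39.8 |
| 40.0 | 14.5 | 1.4 | 40.0 |
| 60.0 | 18.4 | 0 | 38.1 |

(readings scatter by 1 percentage point)

- G is single-handed; J and L are mirror images of each other, charged as a racemate, each of them at the stated concentration
- reactions considered so far: G + J -> E; G + L -> D; J <-> L; G <-> Q
- an excess is the difference of the two amounts in percent of their sum
- "hardly changes" means that all values lie within two and a half points (for a concentration: within two and a half percent of the largest)
- the handed part of G does not stay in what it makes, so the products of the two hands are mirror images too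

* excess of E over D at the end for autumn, noon, dawn, midnight, winter, in this order
* how the row runs (rises, then falls / rises all the way / falls all the way / falls, then rises / hardly changes)

D is the small thing here, so reckon only D against E. Each step takes one G, so cG cancels from the ratio of their rates, and G lost to Q cancels with it. Over a run, D/E is m/s, where m is the ratio of L to J averaged over the making of E. The excess is then one minus D/E, over one plus D/E.

On Saturday the E readings sum to 56.8% and the D readings to 2.00%. At 60.0 min, L stands at 43.5% by balance against J at 38.1%, a ratio of 1.14, so I take m as 1.07, midway from one. That gives 30.4 for s, the selectivity factor, how much faster G takes J than L at equal amounts.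

The objection is that the D sum scatters by 2.2 percentage points, about its own size, so s is a weak reading. But s is common to every flask: it scales all the shortfalls by about one factor and leaves their order to m.

Autumn's charge lies near Saturday's 0.57 M, so with Saturday's m its excess is 93.2%. Winter's charge is 4.39 times Saturday's, and with no feed from L, scaling Saturday's use of J by the charge puts its end ratio at roughly 7.48. Yet by that balance L fed J on Saturday, having lost 6.5 points, a reading with its scatter. I judge winter's end ratio near 2 and its m at 1.50, which gives 90.6%.

The forecast reads 93%, 92.5%, 91%, 89%, 86%, and the row falls all the way: “At high G, J is consumed faster than it is replenished”. Its winter value lies below mine.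

The flask gives 92.7%, 92.4%, 91.8%, 90.9%, 89.1%, and the row falls all the way.

    G + J → E (k = 4.30 × 10⁻⁴ /M/s)
    G + L → D (k = 1.50 × 10⁻⁵ /M/s)
    J ⇌ L (k = 2.60 × 10⁻⁴ /s)
    G ⇌ Q (K = 1.50, k = 4.20 × 10⁻⁴ /s)

L over J ended at 2.01 in winter against 1.11 in autumn. Run s backwards: winter's excess becomes an m of 1.75, a reading below that end ratio. In midnight's flask the same s turns 90.9% into an m of 1.45, below the end ratio of 1.51.

The data were computed with made-up constants, and the scatter is random.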